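## Retrosynthetic overview

- Key step, last: a twofold, reagent-controlled (S,S)-epoxidation of the C34 hexaene closes both oxirane rings (four C–O bonds, stereocentres C10, C11, C14, C15) in one operation.
- The hexaene is cut at C8–C9 and C16–C17: two successive copper-catalysed alkyl–allyl couplings join the Grignard reagents of two C12 half-bromides to a central (2E,6E)-C10 dichloride made by a double Wittig reaction.
- The half-bromides are epimers at the terminal centre (C3 vs C22); both come from one allylic chloride by copper-catalysed SN2′ methylation with mirror-image ligands.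
- That chloride comes from myrcene: a new CuH-catalysed enantioselective 4,3-hydroxymethylation with CO2 sets C7/C18 and leaves the C6/C19 methylidene; then Appel, SeO2 and Corey–Kim reactions.
- Ring order: no ring exists before the last step; the C10–C11 and C14–C15 oxiranes are formed together.

Atom labels C1–C24 are those of the target main chain (oxiranes at C10–C11 and C14–C15). Assumption: the sense of induction of the chiral ligands in steps 4, 8 and 9 is as written; if a pilot run shows the opposite, the mirror-image ligand, equally available, is used.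

## Route

Step 1
Reactants: 1 2,5-dimethoxytetrahydrofuran; 2 ethyl 2-(triphenylphosphoranylidene)propanoate
Product: 4 diethyl (2E,6E)-2,7-dimethylocta-2,6-dienedioate, via succinaldehyde 3 (not isolated)
Conditions: H2O, Amberlyst 15, 70 °C; filter; then 2 (2.3 equiv), H2O–CH2Cl2, 20 °C
Reagents that add atoms: none
Why: Acid hydrolysis of the bis-acetal gives succinaldehyde 3, which undergoes a twofold Wittig olefination with the stabilised α-methyl ylide 2; such ylides give the (E)-2-methyl-2-enoate at each end (≥95:5).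

Step 2
Reactants: 4 diethyl (2E,6E)-2,7-dimethylocta-2,6-dienedioate
Product: 5 (2E,6E)-2,7-dimethylocta-2,6-diene-1,8-diol
Conditions: i-Bu2AlH (4.4 equiv), CH2Cl2, −78 to 0 °C; aq. potassium sodium tartrate
Reagents that add atoms: none
Why: 1,2-Reduction of the α,β-unsaturated esters with i-Bu2AlH gives the bis-allylic alcohol without touching the alkene geometry.

Step 3
Reactants: 5 (2E,6E)-2,7-dimethylocta-2,6-diene-1,8-diol
Product: 6 (2E,6E)-1,8-dichloro-2,7-dimethylocta-2,6-diene
Conditions: N-chlorosuccinimide (2.4 equiv), Me2S (2.6 equiv), CH2Cl2, −20 to 0 °C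
Reagents that add atoms: N-chlorosuccinimide, ClN1C(=O)CCC1=O
Why: Corey–Kim chlorination; the alkoxysulfonium chloride collapses by SN2 attack of chloride at the primary allylic carbon, so there is no allylic transposition and no E/Z loss.

Step 4
Reactants: 7 β-myrcene
Product: 10 (2S)-2,7-dimethyl-3-methylideneoct-6-en-1-ol, via silyl ester 8 (not isolated), via silyl ether 9 (not isolated)
Conditions: Cu(OAc)2 (5 mol%), (R)-DTBM-SEGPHOS (6 mol%), (MeO)2MeSiH (4 equiv), CO2 (1 atm), cyclohexane, 60 °C; then K2CO3 (cat.), MeOH, 20 °C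
Reagents that add atoms: carbon dioxide, O=C=O
Why: Proposed new method: enantioselective 4,3-reductive hydroxymethylation of a 2-alkyl-1,3-diene with CO2; the ligand-bound CuH adds to the unhindered vinyl group of 7 (H to the terminal CH2, which becomes the methyl on C7/C18), the resulting 1,2-disubstituted allylcopper sits as the primary σ-allyl and takes up CO2 through a six-membered SE2′ transition state at the γ-carbon, so the new C–C bond, the (S)-stereocentre and the methylidene group arise together under ligand control, after which the silane turns copper over and reduces silyl ester 8 to silyl ether 9 in the same flask while the isolated trisubstituted alkene is left alone; the closest known reaction types are the CuH/DTBM-SEGPHOS reductive hydroxymethylation of styrenes and 1-aryl-1,3-dienes with CO2 and a hydrosilane, and the CuH-catalysed 4,3-selective allylation of ketones with 2-substituted dienes, neither of which has been shown for CO2 with a 2-alkyl diene.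

Step 5
Reactants: 10 (2S)-2,7-dimethyl-3-methylideneoct-6-en-1-ol
Product: 11 (7S)-8-bromo-2,7-dimethyl-6-methylideneoct-2-ene
Conditions: CBr4 (1.2 equiv), PPh3 (1.25 equiv), CH2Cl2, 0 °C
Reagents that add atoms: carbon tetrabromide, BrC(Br)(Br)Br
Why: Appel reaction; bromide displaces the oxyphosphonium group by SN2 at the primary carbon, and the adjacent stereocentre and both alkenes take no part.

Step 6
Reactants: 11 (7S)-8-bromo-2,7-dimethyl-6-methylideneoct-2-ene
Product: 12 (2E,7S)-8-bromo-2,7-dimethyl-6-methylideneoct-2-en-1-ol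
Conditions: SeO2 (0.5 equiv), t-BuOOH (70% aq., 2 equiv), salicylic acid (10 mol%), CH2Cl2, 0 to 20 °C, stopped at about 60% conversion (11 recovered)
Reagents that add atoms: selenium dioxide (oxygen carrier), O=[Se]=O; tert-butyl hydroperoxide (terminal oxidant), CC(C)(C)OO
Why: Catalytic SeO2/t-BuOOH allylic oxidation (ene reaction, then [2,3]-sigmatropic shift) attacks the (E)-methyl of the electron-rich trisubstituted alkene fastest and gives the (E)-allylic alcohol; partial conversion spares the slower allylic sites of the 1,1-disubstituted alkene, and the alkyl bromide is inert.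

Step 7
Reactants: 12 (2E,7S)-8-bromo-2,7-dimethyl-6-methylideneoct-2-en-1-ol
Product: 13 (2E,7S)-8-bromo-1-chloro-2,7-dimethyl-6-methylideneoct-2-ene
Conditions: N-chlorosuccinimide (1.2 equiv), Me2S (1.3 equiv), CH2Cl2, −20 to 0 °C
Reagents that add atoms: N-chlorosuccinimide, ClN1C(=O)CCC1=O
Why: Corey–Kim chlorination of the primary allylic alcohol by SN2 collapse of the alkoxysulfonium chloride, with the (E)-alkene and the primary bromide unchanged.

Step 8
Reactants: 13 (2E,7S)-8-bromo-1-chloro-2,7-dimethyl-6-methylideneoct-2-ene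
Product: 14 (2S,6R)-1-bromo-2,6,7-trimethyl-3-methylideneoct-7-ene
Conditions: MeMgBr (1.2 equiv, slow addition), copper thiophene-2-carboxylate Cu(O2CC4H3S) (3 mol%), (S,S,S)-L1 (3.3 mol%; L1 = 1,1′-binaphthyl-2,2′-diyl N,N-bis[1-(2-methoxyphenyl)ethyl]phosphoramidite), CH2Cl2, −78 °C
Reagents that add atoms: methylmagnesium bromide, C[Mg]Br
Why: Copper-catalysed asymmetric allylic alkylation (SN2′) of a β-methyl allylic chloride with a Grignard reagent and a phosphoramidite ligand; methyl is delivered to the γ-carbon under ligand control, which sets C3 as R (6R in 14) and creates the isopropenyl end, while the remote C7 centre has no influence and the primary bromide does not react at −78 °C.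

Step 9
Reactants: 13 (2E,7S)-8-bromo-1-chloro-2,7-dimethyl-6-methylideneoct-2-ene
Product: 15 (2S,6S)-1-bromo-2,6,7-trimethyl-3-methylideneoct-7-ene
Conditions: MeMgBr (1.2 equiv, slow addition), copper thiophene-2-carboxylate Cu(O2CC4H3S) (3 mol%), (R,R,R)-L1 (3.3 mol%), CH2Cl2, −78 °C
Reagents that add atoms: methylmagnesium bromide, C[Mg]Br
Why: The same copper-catalysed asymmetric SN2′ methylation with the mirror-image ligand gives the opposite configuration at the new centre, which becomes C22 (S) of the target (6S in 15).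

Step 10
Reactants: 14 (2S,6R)-1-bromo-2,6,7-trimethyl-3-methylideneoct-7-ene; 6 (2E,6E)-1,8-dichloro-2,7-dimethylocta-2,6-diene
Product: 17 (2E,6E,10R,14R)-1-chloro-2,7,10,14,15-pentamethyl-11-methylidenehexadeca-2,6,15-triene, via Grignard reagent 16 (not isolated)
Conditions: Mg, LiCl, THF, 0 to 20 °C; then added slowly to 6 (4 equiv), Li2CuCl4 (3 mol%), THF, −30 to 0 °C
Reagents that add atoms: none
Why: Kochi-type Li2CuCl4-catalysed cross-coupling of a primary alkyl Grignard reagent with a primary allylic chloride (SN2 at C9, alkene geometry kept); the Grignard reagent is made at or below 20 °C so that its β-stereocentre is not scrambled by homoallyl–cyclopropylcarbinyl exchange, and the excess of 6 (recovered) holds the reaction at mono-substitution.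

Step 11
Reactants: 15 (2S,6S)-1-bromo-2,6,7-trimethyl-3-methylideneoct-7-ene; 17 (2E,6E,10R,14R)-1-chloro-2,7,10,14,15-pentamethyl-11-methylidenehexadeca-2,6,15-triene
Product: 19 (3R,7R,10E,14E,18R,22S)-2,3,7,10,15,18,22,23-octamethyl-6,19-dimethylidenetetracosa-1,10,14,23-tetraene, via Grignard reagent 18 (not isolated)
Conditions: Mg, LiCl, THF, 0 to 20 °C; then 17, Li2CuCl4 (3 mol%), THF, −30 to 0 °C
Reagents that add atoms: none
Why: The same Li2CuCl4-catalysed alkyl–allyl coupling at the remaining allylic chloride forms C16–C17; no stereocentre is made and both (E)-alkenes are kept.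

Step 12
Reactants: 19 (3R,7R,10E,14E,18R,22S)-2,3,7,10,15,18,22,23-octamethyl-6,19-dimethylidenetetracosa-1,10,14,23-tetraene
Product: 20 (3R,7R,10S,11S,14S,15S,18R,22S)-10,11:14,15-diepoxy-2,3,7,10,15,18,22,23-octamethyl-6,19-dimethylidenetetracosa-1,23-diene
Conditions: 1,2:4,5-di-O-isopropylidene-β-L-erythro-2,3-hexodiulo-2,6-pyranose (L-fructose-derived Shi ketone, 0.6 equiv), KHSO5 (as Oxone, 2KHSO5·KHSO4·K2SO4; 2.8 equiv KHSO5), K2CO3, Bu4NHSO4 (cat.), MeCN–dimethoxymethane–aq. Na2B4O7/Na2EDTA buffer (pH 10.5), 0 °C, stopped when the mono-epoxide is consumed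
Reagents that add atoms: potassium peroxymonosulfate, [K+].OOS(=O)(=O)[O-]
Why: Shi asymmetric epoxidation; the chiral dioxirane made in the flask from the L-fructose-derived ketone transfers oxygen through a spiro transition state to the electron-rich (E)-trisubstituted alkenes much faster than to the four 1,1-disubstituted alkenes and gives the (S,S)-oxirane at each site by reagent control, which forms the four C–O bonds and sets C10, C11, C14 and C15 in one operation.

## Compound list

1 | 2,5-dimethoxytetrahydrofuran (cis/trans mixture) | COC1CCC(OC)O1 | starting material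
2 | ethyl 2-(triphenylphosphoranylidene)propanoate | CCOC(=O)C(C)=P(c1ccccc1)(c1ccccc1)c1ccccc1 | starting material
3 | succinaldehyde (butanedial) | O=CCCC=O | intermediate (not isolated)
4 | diethyl (2E,6E)-2,7-dimethylocta-2,6-dienedioate | CCOC(=O)/C(C)=C/CC/C=C(\C)C(=O)OCC | intermediate
5 | (2E,6E)-2,7-dimethylocta-2,6-diene-1,8-diol | OC/C(C)=C/CC/C=C(\C)CO | intermediate
6 | (2E,6E)-1,8-dichloro-2,7-dimethylocta-2,6-diene | ClC/C(C)=C/CC/C=C(\C)CCl | intermediate
7 | β-myrcene (7-methyl-3-methylideneocta-1,6-diene) | CC(C)=CCCC(=C)C=C | starting material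
8 | dimethoxy(methyl)silyl (2S)-2,7-dimethyl-3-methylideneoct-6-enoate | CO[Si](C)(OC)OC(=O)[C@@H](C)C(=C)CCC=C(C)C | intermediate (not isolated)
9 | {[(2S)-2,7-dimethyl-3-methylideneoct-6-en-1-yl]oxy}dimethoxy(methyl)silane | CO[Si](C)(OC)OC[C@@H](C)C(=C)CCC=C(C)C | intermediate (not isolated)
10 | (2S)-2,7-dimethyl-3-methylideneoct-6-en-1-ol | OC[C@@H](C)C(=C)CCC=C(C)C | intermediate
11 | (7S)-8-bromo-2,7-dimethyl-6-methylideneoct-2-ene | BrC[C@@H](C)C(=C)CCC=C(C)C | intermediate
12 | (2E,7S)-8-bromo-2,7-dimethyl-6-methylideneoct-2-en-1-ol | OC/C(C)=C/CCC(=C)[C@H](C)CBr | intermediate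
13 | (2E,7S)-8-bromo-1-chloro-2,7-dimethyl-6-methylideneoct-2-ene | ClC/C(C)=C/CCC(=C)[C@H](C)CBr | intermediate
14 | (2S,6R)-1-bromo-2,6,7-trimethyl-3-methylideneoct-7-ene (left half, C1–C8) | C=C(C)[C@H](C)CCC(=C)[C@H](C)CBr | intermediate
15 | (2S,6S)-1-bromo-2,6,7-trimethyl-3-methylideneoct-7-ene (right half, C17–C24) | C=C(C)[C@@H](C)CCC(=C)[C@H](C)CBr | intermediate
16 | [(2S,6R)-2,6,7-trimethyl-3-methylideneoct-7-en-1-yl]magnesium bromide | C=C(C)[C@H](C)CCC(=C)[C@H](C)C[Mg]Br | intermediate (not isolated)
17 | (2E,6E,10R,14R)-1-chloro-2,7,10,14,15-pentamethyl-11-methylidenehexadeca-2,6,15-triene | C=C(C)[C@H](C)CCC(=C)[C@H](C)CC/C(C)=C/CC/C=C(\C)CCl | intermediate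
18 | [(2S,6S)-2,6,7-trimethyl-3-methylideneoct-7-en-1-yl]magnesium bromide | C=C(C)[C@@H](C)CCC(=C)[C@H](C)C[Mg]Br | intermediate (not isolated)
19 | (3R,7R,10E,14E,18R,22S)-2,3,7,10,15,18,22,23-octamethyl-6,19-dimethylidenetetracosa-1,10,14,23-tetraene | C=C(C)[C@H](C)CCC(=C)[C@H](C)CC/C(C)=C/CC/C=C(\C)CC[C@@H](C)C(=C)CC[C@H](C)C(=C)C | intermediate
20 | (3R,7R,10S,11S,14S,15S,18R,22S)-10,11:14,15-diepoxy-2,3,7,10,15,18,22,23-octamethyl-6,19-dimethylidenetetracosa-1,23-diene | C=C(C)[C@H](C)CCC(=C)[C@H](C)CC[C@]1(C)O[C@H]1CC[C@@H]1O[C@@]1(C)CC[C@@H](C)C(=C)CC[C@H](C)C(=C)C | target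

## Step count and risks

Total step count: 12.
Longest linear sequence: 8 steps (steps 4, 5, 6, 7, 8, 10, 11, 12; 7 → 10 → 11 → 12 → 13 → 14 → 17 → 19 → 20).

Three steps most likely to fail:

Step 4 (the proposed new method). The risks are 4,1- instead of 4,3-addition and an insufficient ee on a 2-alkyl diene. The fallback uses known chemistry, sets out from myrcene 7 and comes back at alcohol 10. Titanocene-catalysed hydromagnesiation (n-PrMgBr, Cp2TiCl2 5 mol%, Et2O, 20 °C) gives the allylic Grignard reagent [2-(4-methylpent-3-en-1-yl)but-2-en-1-yl]magnesium bromide F1. F1 adds to monomeric formaldehyde (cracked paraformaldehyde) through its γ-carbon to give racemic 2,7-dimethyl-3-methylideneoct-6-en-1-ol F2. A lipase kinetic resolution (Amano lipase PS, vinyl acetate, i-Pr2O) acetylates the (S)-enantiomer faster, as is the rule for 2-methyl primary alcohols, and gives (2S)-2,7-dimethyl-3-methylideneoct-6-en-1-yl acetate F3; it is taken at about 40% conversion and the cycle is repeated if the ee is short. K2CO3 in MeOH then releases 10.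

Step 8 (step 9 is the same reaction with the mirror-image ligand). The risk is that MeMgBr with an aliphatic γ-substituent gives a modest SN2′/SN2 ratio or ee. The fallback sets out from allylic alcohol 12 and comes back at 14; it sets the terminal centre through a C–O bond instead. Sharpless asymmetric epoxidation (Ti(OiPr)4, L-(+)-diethyl tartrate, t-BuOOH, 4 Å molecular sieves, CH2Cl2, −20 °C) gives (2S,3S,7S)-8-bromo-2,3-epoxy-2,7-dimethyl-6-methylideneoctan-1-ol F4. Me3Al (hexane–CH2Cl2, 0 °C) opens the epoxide at C3 with inversion to give (2R,3R,7S)-8-bromo-2,3,7-trimethyl-6-methylideneoctane-1,2-diol F5. Thiophosgene and 4-(dimethylamino)pyridine give the cyclic thiocarbonate (4R)-4-[(2R,6S)-7-bromo-6-methyl-5-methylideneheptan-2-yl]-4-methyl-1,3-dioxolane-2-thione F6. Corey–Winter olefination under Corey–Hopkins conditions (1,3-dimethyl-2-phenyl-1,3,2-diazaphospholidine, 40 °C, mild enough for the alkyl bromide) gives 14.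

Step 12. The risks are over-oxidation at the four 1,1-disubstituted alkenes before both trisubstituted alkenes are consumed, and an inseparable minor diastereomer. The fallback sets out from diol 5 and comes back at target 20; it installs the oxiranes first and never exposes a 1,1-disubstituted alkene to an oxidant. Twofold Sharpless asymmetric epoxidation of 5 (Ti(OiPr)4, L-(+)-diethyl tartrate, t-BuOOH, 4 Å molecular sieves, CH2Cl2, −20 °C) gives (2S,3S,6S,7S)-2,3:6,7-diepoxy-2,7-dimethyloctane-1,8-diol F7; the double reaction raises the ee of the C2-symmetric product. Tf2O and 2,6-lutidine (CH2Cl2, −78 °C) give (2S,3S,6S,7S)-2,3:6,7-diepoxy-2,7-dimethyloctane-1,8-diyl bis(trifluoromethanesulfonate) F8. Grignard reagent 16 (1 equiv) is added to F8 (3 equiv) with CuBr·SMe2 (10 mol%) in Et2O at −78 °C and displaces one triflate to give (2S,3S,6S,7S,10R,14R)-2,3:6,7-diepoxy-2,7,10,14,15-pentamethyl-11-methylidenehexadec-15-en-1-yl trifluoromethanesulfonate F9. Grignard reagent 18 under the same conditions then gives 20.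

Further compounds

F1 | step 4 | [2-(4-methylpent-3-en-1-yl)but-2-en-1-yl]magnesium bromide | CC=C(CCC=C(C)C)C[Mg]Br
F2 | step 4 | racemic 2,7-dimethyl-3-methylideneoct-6-en-1-ol | OCC(C)C(=C)CCC=C(C)C
F3 | step 4 | (2S)-2,7-dimethyl-3-methylideneoct-6-en-1-yl acetate | CC(=O)OC[C@@H](C)C(=C)CCC=C(C)C
F4 | step 8 | (2S,3S,7S)-8-bromo-2,3-epoxy-2,7-dimethyl-6-methylideneoctan-1-ol | OC[C@]1(C)O[C@H]1CCC(=C)[C@H](C)CBr
F5 | step 8 | (2R,3R,7S)-8-bromo-2,3,7-trimethyl-6-methylideneoctane-1,2-diol | OC[C@](C)(O)[C@H](C)CCC(=C)[C@H](C)CBr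
F6 | step 8 | (4R)-4-[(2R,6S)-7-bromo-6-methyl-5-methylideneheptan-2-yl]-4-methyl-1,3-dioxolane-2-thione | S=C1OC[C@](C)(O1)[C@H](C)CCC(=C)[C@H](C)CBr
F7 | step 12 | (2S,3S,6S,7S)-2,3:6,7-diepoxy-2,7-dimethyloctane-1,8-diol | OC[C@]1(C)O[C@H]1CC[C@@H]1O[C@@]1(C)CO
F8 | step 12 | (2S,3S,6S,7S)-2,3:6,7-diepoxy-2,7-dimethyloctane-1,8-diyl bis(trifluoromethanesulfonate) | FC(F)(F)S(=O)(=O)OC[C@]1(C)O[C@H]1CC[C@@H]1O[C@@]1(C)COS(=O)(=O)C(F)(F)F
F9 | step 12 | (2S,3S,6S,7S,10R,14R)-2,3:6,7-diepoxy-2,7,10,14,15-pentamethyl-11-methylidenehexadec-15-en-1-yl trifluoromethanesulfonate | C=C(C)[C@H](C)CCC(=C)[C@H](C)CC[C@]1(C)O[C@H]1CC[C@@H]1O[C@@]1(C)COS(=O)(=O)C(F)(F)F
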